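Cuts: the γ-lactone at C8–C17 and at the C7–O acyl bond; the ten-membered ring at C5–C6, with the transannular C3–C8 bond re-formed (retro oxy-Cope); the side arms at C3–C4 (propargyl Claisen) and C7–C8 (chloroacetylide); the decalin at C1–C14 and C10–C11 (quinone Diels–Alder).
Forward: rings A and B are made together as a decalin, the 11,20-epoxide is set on ring A, ring B (C1, C2, C3, C8, C9, C10) is expanded from six to ten members, the lactone is closed last, and chloride opens the epoxide in the final step.
Enabling feature: in the ring C1–C10 the Z C3=C4 bond, the exocyclic C5=C16 bond, chlorine on C6 and oxygen on C7 and C8 sit exactly where a [3,3] shift of a C3-allenyl / C8-(E)-2-chlorovinyl carbinol pair across a C3–C8 bond leaves them, so the 6-10 bicycle maps onto an angular-methyl trans-decalin.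
Stereochemistry: C1 from the chiral Lewis acid in the cycloaddition; C10, C2, C9 and C11 by thermodynamic and steric control on the trans-decalin; C12 by reduction followed by Mitsunobu inversion; C6 and the Z alkene from the chair transition state; C7 from exterior-face enolate hydroxylation followed by Mitsunobu inversion; C8 and C17 from the tethered Reformatsky closure.

Key step: step 20

Assumption: the (R)-configured oxazaborolidinium salt is taken to expose the quinone face that leads to the C1 configuration of the target; its mirror image is used instead if the first adduct proves antipodal.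
Convention: briarane numbering is used on every intermediate (ring A = C1, C10, C11, C12, C13, C14); β is the face of the C15 methyl group on C1, α the opposite face.

Step 1
Reactants: 1 2-methyl-1,4-benzoquinone
Product: 2 2,4,5-triacetoxytoluene
Conditions: Ac2O, H2SO4 (cat.), 40 °C
Reagents that add atoms: acetic anhydride CC(=O)OC(C)=O
Why: Thiele–Winter acetoxylation, in which acid-promoted conjugate addition of acetate to the quinone carbon para to the methyl-bearing carbon, enolisation and O-acetylation give the 1,2,4-trioxygenated arene as one regioisomer.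

Step 2
Reactants: 2 2,4,5-triacetoxytoluene
Product: 4 2-hydroxy-5-methyl-1,4-benzoquinone, via 5-methylbenzene-1,2,4-triol 3 (not isolated)
Conditions: HCl, MeOH, reflux; then FeCl3, H2O, 0 °C
Reagents that add atoms: none
Why: Acid-catalysed transesterification frees the air-sensitive triol, whose para-related hydroxyl pair is then oxidised by FeCl3 (hydroquinone-to-quinone oxidation), leaving the third hydroxyl as a vinylogous acid.

Step 3
Reactants: 4 2-hydroxy-5-methyl-1,4-benzoquinone; 5 prop-2-yn-1-ol
Product: 6 2-methyl-5-(prop-2-ynyloxy)-1,4-benzoquinone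
Conditions: 5 (excess, as solvent), BF3·OEt2 (cat.), 50 °C
Reagents that add atoms: none
Why: The hydroxyquinone behaves as a vinylogous carboxylic acid, so acid-catalysed addition–elimination of the alcohol at the enol carbon (a Fischer-type etherification) gives the propargyl ether with water as the only by-product.

Step 4
Reactants: 7 (E)-4-methoxybut-3-en-2-one
Product: 8 (E)-1-methoxy-3-(trimethylsilyloxy)buta-1,3-diene
Conditions: Me3SiCl, Et3N, ZnCl2 (cat.), benzene, 40 °C
Reagents that add atoms: chlorotrimethylsilane C[Si](C)(C)Cl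
Why: Silyl enol ether formation by soft enolisation at the only enolisable position, the methyl group, gives the 1-methoxy-3-silyloxy diene.

Step 5
Reactants: 8 (E)-1-methoxy-3-(trimethylsilyloxy)buta-1,3-diene
Product: 9 (E)-1,5-dimethoxypent-1-en-3-one
Conditions: MeOCH2Cl, ZnBr2 (2 mol %), CH2Cl2, −40 °C to 0 °C
Reagents that add atoms: chloromethyl methyl ether COCCl
Why: Mukaiyama-type alkylation of a silyl enol ether by an α-chloro ether, in which the methoxymethyl cation is captured at the terminal CH2 of the dienol ether and loss of Me3SiCl restores the enone, supplies the future C20 and avoids the O-alkylation to which the free lithium enolate is prone.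

Step 6
Reactants: 9 (E)-1,5-dimethoxypent-1-en-3-one
Product: 10 (1E,3Z)-3-(tert-butyldimethylsilyloxy)-1,5-dimethoxypenta-1,3-diene
Conditions: t-BuMe2SiOTf, Et3N, Et2O, 0 °C
Reagents that add atoms: tert-butyldimethylsilyl trifluoromethanesulfonate CC(C)(C)[Si](C)(C)OS(=O)(=O)C(F)(F)F
Why: Silyl enol ether formation with a silyl triflate and Et3N gives the thermodynamically preferred (Z)-enol ether, so the methoxymethyl group points outward in the s-cis diene.

Step 7
Reactants: 6 2-methyl-5-(prop-2-ynyloxy)-1,4-benzoquinone; 10 (1E,3Z)-3-(tert-butyldimethylsilyloxy)-1,5-dimethoxypenta-1,3-diene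
Product: 11 cis-fused cycloadduct (C2 and C9 ketones, C3=C8 enol ether with O-propargyl on C8, C12=C13 silyl enol ether, 15-methyl β, H-10 β, 14α-OMe, 11α-CH2OMe)
Conditions: 10 (1.5 equiv), oxazaborolidinium salt (C24H25BNO)[N(SO2CF3)2] made from (R)-α,α-diphenylprolinol, o-tolylboroxine and HN(SO2CF3)2 (20 mol %), CH2Cl2, −78 °C
Reagents that add atoms: none
Why: Catalytic enantioselective Diels–Alder reaction in which the cationic boron Lewis acid is expected to bind the more basic vinylogous-ester carbonyl (C2=O), which makes C10 the electrophilic terminus so that the nucleophilic C11 end of the diene bonds to C10 and C14 to C1, while endo addition on the quinone face left open by the catalyst sets C1, C10, C11 and C14 together.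

Step 8
Reactants: 11 cis-fused cycloadduct
Product: 12 trans-fused enedione (10-epimer of 11, H-10 α)
Conditions: 1,8-diazabicyclo[5.4.0]undec-7-ene (DBU, 0.1 equiv), toluene, rt
Reagents that add atoms: none
Why: Base-mediated epimerisation through the C9 enolate, the only one that touches a ring-fusion carbon, leads to the trans-fused enedione with the C11 side chain equatorial, the thermodynamic isomer as is usual for angular-methyl quinone adducts.

Step 9
Reactants: 12 trans-fused enedione
Product: 13 trans-decalin 2β,9β-diol (both enol ethers retained)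
Conditions: i-Bu2AlH (4 equiv), CH2Cl2, −78 °C; aqueous potassium sodium tartrate
Reagents that add atoms: none
Why: 1,2-Reduction of both carbonyls by the aluminium hydride from the α face, because at C9 the axial path is blocked by the 1,3-diaxial C15 methyl (equatorial hydride, axial 9β-alcohol) and at C2 the adjacent axial methyl likewise forces α attack (equatorial 2β-alcohol), while the vinylogous ester is reduced 1,2 so that the C3=C8 enol ether survives.

Step 10
Reactants: 13 trans-decalin 2β,9β-diol
Product: 14 2β,9β-bis(4-methoxybenzyl) ether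
Conditions: NaH, 4-MeOC6H4CH2Br, Bu4NI (cat.), DMF, 0 °C to rt
Reagents that add atoms: 4-methoxybenzyl bromide COc1ccc(CBr)cc1
Why: Williamson etherification of both alkoxides under basic conditions, which the acid-labile C3=C8 enol ether and the silyl enol ether tolerate.

Step 11
Reactants: 14 2β,9β-bis(4-methoxybenzyl) ether
Product: 16 cross-conjugated dienone (C12 ketone, C13=C14, exocyclic C11=C20), via 11α-methoxymethyl enone 15 (not isolated)
Conditions: Bu4NF (1.1 equiv), THF, 0 °C; then DBU (3 equiv), 40 °C
Reagents that add atoms: none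
Why: Fluoride cleaves the silyl enol ether to the C12 enolate, which expels the β-methoxide at C14 (E1cB) to give enone 15, after which DBU enolises C11 and a second E1cB loss of methoxide from C20 gives the exocyclic methylene, removing the C11 and C14 centres that are no longer needed.

Step 12
Reactants: 16 cross-conjugated dienone
Product: 17 11,20-epoxy enone (epoxide oxygen α on C11, C20 β)
Conditions: t-BuOOH (anhydrous, in decane), DBU, CH2Cl2, 0 °C
Reagents that add atoms: tert-butyl hydroperoxide CC(C)(C)OO
Why: Weitz–Scheffer epoxidation in which the hydroperoxide anion adds only to the unhindered exocyclic terminus C20 (C14 is shielded by the quaternary C1) and the resulting enolate closes onto oxygen through C11 from the α face, away from the syn-axial C15 methyl and the axial C9 ether.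

Step 13
Reactants: 17 11,20-epoxy enone
Product: 18 12β-allylic alcohol
Conditions: NaBH4, CeCl3·7H2O, MeOH–THF, −78 °C
Reagents that add atoms: none
Why: Luche 1,2-reduction in which hydride reaches C12 from the α face, anti to the pseudo-axial C20 methylene of the spiro-epoxide that blocks the β face, so the alcohol emerges 12β (equatorial), epimeric to what the target needs.

Step 14
Reactants: 18 12β-allylic alcohol
Product: 19 12α 4-nitrobenzoate
Conditions: PPh3, DIAD, toluene, 0 °C to rt; 4-O2NC6H4CO2H added last
Reagents that add atoms: 4-nitrobenzoic acid OC(=O)c1ccc(cc1)[N+](=O)[O-]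
Why: Mitsunobu reaction in which the carboxylate displaces the activated allylic 12β-oxyphosphonium group from the open α face (SN2), inverting C12 to the required 12α configuration, cis to the epoxide oxygen.

Step 15
Reactants: 19 12α 4-nitrobenzoate
Product: 20 12α-allylic alcohol
Conditions: K2CO3, MeOH, 0 °C
Reagents that add atoms: none
Why: Base-catalysed transesterification removes the electron-poor benzoate and leaves the epoxide intact, because the 12α-alkoxide is cis to the epoxide oxygen and cannot open it from the rear (no Payne rearrangement).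

Step 16
Reactants: 20 12α-allylic alcohol
Product: 21 2β,9β,12α-tris(4-methoxybenzyl) ether with the C8 propargyl enol ether (C3=C8)
Conditions: NaH, 4-MeOC6H4CH2Br, Bu4NI (cat.), THF–DMF, 0 °C to rt
Reagents that add atoms: 4-methoxybenzyl bromide COc1ccc(CBr)cc1
Why: Williamson etherification gives the third 4-methoxybenzyl ether, so all three secondary oxygens carry the same base-stable group that can be removed in one oxidative step.

Step 17
Reactants: 21 tris(4-methoxybenzyl) ether with the C8 propargyl enol ether
Product: 22 C8 ketone with a 3α (equatorial) propa-1,2-dienyl group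
Conditions: toluene, 2,6-di-tert-butyl-4-methylpyridine (5 mol %), 130 °C, sealed tube
Reagents that add atoms: none
Why: Propargyl vinyl ether Claisen rearrangement ([3,3]) forms C3–C4 and turns the alkyne into the allene while C8 becomes the ketone, the new bond forming on the α face of C3 opposite the axial C15 methyl, which is also the thermodynamically favoured equatorial position.

Step 18
Reactants: 22 C8 ketone with a 3α propa-1,2-dienyl group; 23 (E)-1,2-dichloroethene
Product: 25 8α-(chloroethynyl) 8β-carbinol, via lithium chloroacetylide 24 (not isolated)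
Conditions: 23, MeLi (2.0 equiv), Et2O, 0 °C; CeCl3 (anhydrous), THF, −78 °C; then 22, −78 °C; H2O
Reagents that add atoms: none
Why: 1,2-Addition of an alkynylcerium reagent (from lithium chloroacetylide, itself from dehydrochlorination and deprotonation of 23) to the ketone without enolisation of the acidic C3–H, the slim nucleophile attacking axially from the α face, anti to the axial C9–O bond, so that the alkyne ends axial and cis to the equatorial allenyl group.

Step 19
Reactants: 25 8α-(chloroethynyl) 8β-carbinol
Product: 26 8α-[(E)-2-chlorovinyl] 8β-ol with the cis 3α-allenyl group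
Conditions: LiAlH4, THF, −40 °C to 0 °C; aqueous potassium sodium tartrate
Reagents that add atoms: none
Why: Hydroxyl-directed trans-hydroalumination of the propargylic alkyne (hydride to C7, aluminium to C6) and protonolysis with retention give the (E)-chloroalkene, and at low temperature neither the epoxide nor the allene is reduced.

Step 20
Reactants: 26 8α-[(E)-2-chlorovinyl] 8β-ol with the cis 3α-allenyl group
Product: 29 ten-membered 7-hydroxy 8-ketone (3Z, exocyclic C5=C16, 6-Cl, C7 epimeric to the target), via potassium alkoxide 27 (not isolated), via potassium enolate 28 (not isolated)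
Conditions: KN(SiMe3)2 (1.05 equiv), 18-crown-6, THF, −78 °C to −20 °C; then −78 °C, 2-(phenylsulfonyl)-3-phenyloxaziridine; AcOH
Reagents that add atoms: 2-(phenylsulfonyl)-3-phenyloxaziridine O=S(=O)(c1ccccc1)N1OC1c1ccccc1
Why: Deprotonation gives the C8 potassium alkoxide 27, whose C5=C4–C3–C8–C7=C6 array undergoes an alkoxide-accelerated [3,3] shift in which C3–C8 breaks, the central allene carbon C5 bonds to C6, the orthogonal allene π bond remains as the exocyclic C5=C16 alkene and the oxygen ends as the C7=C8 enolate 28, which the oxaziridine then hydroxylates at C7. The closest known reaction type is the anionic oxy-Cope ring expansion of cis-1,2-dialkenylcyclohexanols to cyclodecenones with oxidation of the resulting enolate by an N-sulfonyloxaziridine in the same flask. The ten-membered ring is closed by four-atom expansion of ring B (C5–C6 bond formation inside a six-membered chair transition state) and not by end-to-end cyclisation, and enolate formation together with release of allene strain makes it irreversible. C6 is set by the chair transition state, in which the (E)-chloroalkene keeps chlorine pseudo-equatorial, and C7 by attack of the oxidant on the exterior face of the enolate, which gives the 7-epi alcohol. The step needs the chair with the C2 arm pseudo-axial, which gives the Z C3=C4 bond and the required C6 configuration, and the rigid trans-decalin secures it by holding the C3 allenyl group equatorial and the C8 chlorovinyl group axial. Loss of chloride from the β-chloro enolate is the competing path, but in the newly formed enolate the C6–Cl bond lies close to the nodal plane of the enolate π system, so oxidation at −78 °C should be faster than the bond rotation that elimination requires.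

Step 21
Reactants: 29 ten-membered 7-hydroxy 8-ketone; 30 (S)-2-bromopropanoic acid
Product: 31 C7 (S)-2-bromopropanoate with the C7 configuration of the target
Conditions: PPh3, DIAD, toluene, 0 °C; 30 added last
Reagents that add atoms: none
Why: Mitsunobu esterification in which the carboxylate displaces the activated C7 oxyphosphonium group with inversion (SN2 next to the carbonyl group) corrects C7 to the configuration of the target and brings in the three carbons of the lactone, while the acidic medium keeps the base-sensitive β-chloro ketone from eliminating.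

Step 22
Reactants: 31 C7 (S)-2-bromopropanoate
Product: 33 tris(4-methoxybenzyl)-protected 8-hydroxy γ-lactone, via samarium enolate 32 (not isolated)
Conditions: SmI2 (2.2 equiv), THF, −78 °C; aqueous NH4Cl
Reagents that add atoms: none
Why: Samarium diiodide-mediated intramolecular Reformatsky reaction in which two-electron reduction of the C–Br bond gives the ester enolate 32, which adds to the C8 ketone through a chelated five-membered transition state on the face syn to the C7–O bond with the C6–C7–C8–C9 chain kept transoid, setting C8 (hydroxyl cis to C6) and placing the C17 methyl away from the C9 branch, a centre that is in any case epimerisable next to the lactone carbonyl.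

Step 23
Reactants: 33 tris(4-methoxybenzyl)-protected 8-hydroxy γ-lactone
Product: 34 2,9,12-triol 11,20-epoxide
Conditions: DDQ (3.5 equiv), CH2Cl2–pH 7 phosphate buffer, 0 °C
Reagents that add atoms: none
Why: Oxidative cleavage of the three 4-methoxybenzyl ethers by DDQ (benzylic hydride abstraction and hydrolysis of the oxocarbenium ions) under buffered neutral conditions that spare the epoxide, the allylic chloride, the diene and the lactone.

Step 24
Reactants: 34 2,9,12-triol 11,20-epoxide
Product: 35 2,9,12-triacetate 11,20-epoxide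
Conditions: Ac2O, pyridine, 4-(dimethylamino)pyridine (cat.), CH2Cl2, 0 °C to rt
Reagents that add atoms: acetic anhydride CC(=O)OC(C)=O
Why: Nucleophile-catalysed acylation of the three secondary alcohols, the tertiary C8 hydroxyl being too hindered to react.

Step 25
Reactants: 35 2,9,12-triacetate 11,20-epoxide
Product: 36 CNP0435497.1
Conditions: LiCl, AcOH, THF, rt
Reagents that add atoms: lithium chloride [Li+].[Cl-]
Why: Regioselective SN2 opening of the 1,1-disubstituted epoxide by chloride at the primary carbon C20 under mild acid assistance leaves the C11–O bond, and hence the C11 configuration, untouched and gives the chlorohydrin of the target.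

Compound list
1 | 2-methyl-1,4-benzoquinone | CC1=CC(=O)C=CC1=O | starting material
2 | 2,4,5-triacetoxytoluene | Cc1cc(OC(C)=O)c(OC(C)=O)cc1OC(C)=O | intermediate
3 | 5-methylbenzene-1,2,4-triol | Cc1cc(O)c(O)cc1O | intermediate
4 | 2-hydroxy-5-methyl-1,4-benzoquinone | CC1=CC(=O)C(O)=CC1=O | intermediate
5 | prop-2-yn-1-ol | C#CCO | starting material
6 | 2-methyl-5-(prop-2-ynyloxy)-1,4-benzoquinone | CC1=CC(=O)C(OCC#C)=CC1=O | intermediate
7 | (E)-4-methoxybut-3-en-2-one | CO/C=C/C(C)=O | starting material
8 | (E)-1-methoxy-3-(trimethylsilyloxy)buta-1,3-diene | CO/C=C/C(=C)O[Si](C)(C)C | intermediate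
9 | (E)-1,5-dimethoxypent-1-en-3-one | CO/C=C/C(=O)CCOC | intermediate
10 | (1E,3Z)-3-(tert-butyldimethylsilyloxy)-1,5-dimethoxypenta-1,3-diene | CO/C=C/C(O[Si](C)(C)C(C)(C)C)=C/COC | intermediate
11 | cis-fused cycloadduct: C2 and C9 ketones, C3=C8 enol ether with O-propargyl on C8, C12=C13 silyl enol ether, 15-methyl β, H-10 β, 14α-OMe, 11α-CH2OMe | C#CCOC1=CC(=O)[C@@]2(C)[C@@H](OC)C=C(O[Si](C)(C)C(C)(C)C)[C@@H](COC)[C@H]2C1=O | intermediate
12 | trans-fused enedione, 10-epimer of 11 (H-10 α) | C#CCOC1=CC(=O)[C@@]2(C)[C@@H](OC)C=C(O[Si](C)(C)C(C)(C)C)[C@@H](COC)[C@@H]2C1=O | intermediate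
13 | trans-decalin 2β,9β-diol with both enol ethers | C#CCOC1=C[C@H](O)[C@@]2(C)[C@@H](OC)C=C(O[Si](C)(C)C(C)(C)C)[C@@H](COC)[C@@H]2[C@@H]1O | intermediate
14 | 2β,9β-bis(4-methoxybenzyl) ether of 13 | C#CCOC1=C[C@H](OCc2ccc(OC)cc2)[C@@]2(C)[C@@H](OC)C=C(O[Si](C)(C)C(C)(C)C)[C@@H](COC)[C@@H]2[C@@H]1OCc1ccc(OC)cc1 | intermediate
15 | C12 enone (C13=C14) still carrying the 11α-CH2OMe group | C#CCOC1=C[C@H](OCc2ccc(OC)cc2)[C@@]2(C)C=CC(=O)[C@@H](COC)[C@@H]2[C@@H]1OCc1ccc(OC)cc1 | intermediate
16 | cross-conjugated dienone: C12 ketone, C13=C14, exocyclic C11=C20 | C#CCOC1=C[C@H](OCc2ccc(OC)cc2)[C@@]2(C)C=CC(=O)C(=C)[C@@H]2[C@@H]1OCc1ccc(OC)cc1 | intermediate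
17 | 11,20-epoxy enone, epoxide oxygen α on C11 and C20 β | C#CCOC1=C[C@H](OCc2ccc(OC)cc2)[C@@]2(C)C=CC(=O)[C@]3(CO3)[C@@H]2[C@@H]1OCc1ccc(OC)cc1 | intermediate
18 | 12β-allylic alcohol of the 11,20-epoxide | C#CCOC1=C[C@H](OCc2ccc(OC)cc2)[C@@]2(C)C=C[C@H](O)[C@]3(CO3)[C@@H]2[C@@H]1OCc1ccc(OC)cc1 | intermediate
19 | 12α 4-nitrobenzoate | C#CCOC1=C[C@H](OCc2ccc(OC)cc2)[C@@]2(C)C=C[C@@H](OC(=O)c3ccc(cc3)[N+](=O)[O-])[C@]3(CO3)[C@@H]2[C@@H]1OCc1ccc(OC)cc1 | intermediate
20 | 12α-allylic alcohol of the 11,20-epoxide | C#CCOC1=C[C@H](OCc2ccc(OC)cc2)[C@@]2(C)C=C[C@@H](O)[C@]3(CO3)[C@@H]2[C@@H]1OCc1ccc(OC)cc1 | intermediate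
21 | 2β,9β,12α-tris(4-methoxybenzyl) ether with the C8 propargyl enol ether (C3=C8) | C#CCOC1=C[C@H](OCc2ccc(OC)cc2)[C@@]2(C)C=C[C@@H](OCc3ccc(OC)cc3)[C@]3(CO3)[C@@H]2[C@@H]1OCc1ccc(OC)cc1 | intermediate
22 | C8 ketone with a 3α (equatorial) propa-1,2-dienyl group | C=C=C[C@H]1[C@H](OCc2ccc(OC)cc2)[C@@]2(C)C=C[C@@H](OCc3ccc(OC)cc3)[C@]3(CO3)[C@@H]2[C@H](OCc2ccc(OC)cc2)C1=O | intermediate
23 | (E)-1,2-dichloroethene | Cl/C=C/Cl | starting material
24 | lithium chloroacetylide | [Li]C#CCl | intermediate
25 | 8α-(chloroethynyl) 8β-carbinol | C=C=C[C@H]1[C@H](OCc2ccc(OC)cc2)[C@@]2(C)C=C[C@@H](OCc3ccc(OC)cc3)[C@]3(CO3)[C@@H]2[C@H](OCc2ccc(OC)cc2)[C@@]1(O)C#CCl | intermediate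
26 | 8α-[(E)-2-chlorovinyl] 8β-ol with the cis 3α-allenyl group | C=C=C[C@H]1[C@H](OCc2ccc(OC)cc2)[C@@]2(C)C=C[C@@H](OCc3ccc(OC)cc3)[C@]3(CO3)[C@@H]2[C@H](OCc2ccc(OC)cc2)[C@@]1(O)/C=C/Cl | intermediate
27 | potassium alkoxide of 26 | C=C=C[C@H]1[C@H](OCc2ccc(OC)cc2)[C@@]2(C)C=C[C@@H](OCc3ccc(OC)cc3)[C@]3(CO3)[C@@H]2[C@H](OCc2ccc(OC)cc2)[C@@]1([O-])/C=C/Cl.[K+] | intermediate
28 | ten-membered potassium enolate (C7=C8 with C6 and C9 trans, 3Z, exocyclic C5=C16, 6-Cl) | C=C1/C=C\[C@H](OCc2ccc(OC)cc2)[C@@]2(C)C=C[C@@H](OCc3ccc(OC)cc3)[C@]3(CO3)[C@@H]2[C@H](OCc2ccc(OC)cc2)/C([O-])=C/[C@H]1Cl.[K+] | intermediate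
29 | ten-membered 7-hydroxy 8-ketone, C7 epimeric to the target | C=C1/C=C\[C@H](OCc2ccc(OC)cc2)[C@@]2(C)C=C[C@@H](OCc3ccc(OC)cc3)[C@]3(CO3)[C@@H]2[C@H](OCc2ccc(OC)cc2)C(=O)[C@H](O)[C@H]1Cl | intermediate
30 | (S)-2-bromopropanoic acid | C[C@H](Br)C(O)=O | starting material
31 | C7 (S)-2-bromopropanoate with the C7 configuration of the target | C=C1/C=C\[C@H](OCc2ccc(OC)cc2)[C@@]2(C)C=C[C@@H](OCc3ccc(OC)cc3)[C@]3(CO3)[C@@H]2[C@H](OCc2ccc(OC)cc2)C(=O)[C@@H](OC(=O)[C@H](C)Br)[C@H]1Cl | intermediate
32 | samarium ester enolate of 31 | C=C1/C=C\[C@H](OCc2ccc(OC)cc2)[C@@]2(C)C=C[C@@H](OCc3ccc(OC)cc3)[C@]3(CO3)[C@@H]2[C@H](OCc2ccc(OC)cc2)C(=O)[C@@H](OC(O[Sm](I)I)=CC)[C@H]1Cl | intermediate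
33 | tris(4-methoxybenzyl)-protected 8-hydroxy γ-lactone (briarane core with 11,20-epoxide) | C=C1/C=C\[C@H](OCc2ccc(OC)cc2)[C@@]2(C)C=C[C@@H](OCc3ccc(OC)cc3)[C@]3(CO3)[C@@H]2[C@H](OCc2ccc(OC)cc2)[C@]2(O)[C@@H](C)C(=O)O[C@H]2[C@H]1Cl | intermediate
34 | 2,9,12-triol 11,20-epoxide | C=C1/C=C\[C@H](O)[C@@]2(C)C=C[C@@H](O)[C@]3(CO3)[C@@H]2[C@H](O)[C@]2(O)[C@@H](C)C(=O)O[C@H]2[C@H]1Cl | intermediate
35 | 2,9,12-triacetate 11,20-epoxide | C=C1/C=C\[C@H](OC(C)=O)[C@@]2(C)C=C[C@@H](OC(C)=O)[C@]3(CO3)[C@@H]2[C@H](OC(C)=O)[C@]2(O)[C@@H](C)C(=O)O[C@H]2[C@H]1Cl | intermediate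
36 | CNP0435497.1 | C=C1/C=C\[C@H](OC(C)=O)[C@@]2(C)C=C[C@@H](OC(C)=O)[C@](O)(CCl)[C@@H]2[C@H](OC(C)=O)[C@]2(O)[C@@H](C)C(=O)O[C@H]2[C@H]1Cl | target

Total step count: 25. Longest linear sequence: 22 steps (steps 1–3 or 4–6, then 7–25).

Steps most likely to fail

Step 20, ring expansion and hydroxylation. The free β-chloro enolate may lose chloride (rotation about C6–C7, then elimination) before the oxidant reaches it, or the alkoxide may fragment heterolytically at C3–C8 instead of rearranging. The fallback sets out from 26 and returns at 29. Silylation of the tertiary alcohol with 1-(trimethylsilyl)imidazole gives the C8 trimethylsilyl ether F2. Heating in o-dichlorobenzene (neutral siloxy-Cope rearrangement) gives the ten-membered trimethylsilyl enol ether F3 without a free enolate ever being present. Rubottom oxidation with dimethyldioxirane at −78 °C and a citric acid work-up then gives the 7-epi hydroxy ketone 29.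

Step 7, cycloaddition. The catalyst may activate the C9 carbonyl instead of the vinylogous-ester carbonyl, so that the diene adds in the opposite orientation (C11 to C1), or the face of the methyl-bearing double bond, which lies far from the binding site, may be poorly discriminated. The fallback sets out from 6 and 10 and returns at 11. BF3·OEt2 (1 equiv) in CH2Cl2 at −78 °C, a monodentate Lewis acid that binds the vinylogous-ester carbonyl of 2-alkoxy-5-methylquinones and so gives the orientation needed here, delivers the racemic cis adduct. Chromatography on a chiral stationary phase separates 11 from its mirror image, the ent-adduct F1, which is set aside.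

Step 22, lactone closure. Electron transfer to the α-acyloxy ketone with reductive loss of the C7 carboxylate may compete with reduction of the C–Br bond, or the enolate may add to the wrong face of C8.

Further compounds
F1 | step 7 | enantiomer of cycloadduct 11 | C#CCOC1=CC(=O)[C@]2(C)[C@H](OC)C=C(O[Si](C)(C)C(C)(C)C)[C@H](COC)[C@@H]2C1=O
F2 | step 20 | C8 trimethylsilyl ether of 26 | C=C=C[C@H]1[C@H](OCc2ccc(OC)cc2)[C@@]2(C)C=C[C@@H](OCc3ccc(OC)cc3)[C@]3(CO3)[C@@H]2[C@H](OCc2ccc(OC)cc2)[C@@]1(O[Si](C)(C)C)/C=C/Cl
F3 | step 20 | ten-membered C7=C8 trimethylsilyl enol ether | C=C1/C=C\[C@H](OCc2ccc(OC)cc2)[C@@]2(C)C=C[C@@H](OCc3ccc(OC)cc3)[C@]3(CO3)[C@@H]2[C@H](OCc2ccc(OC)cc2)/C(O[Si](C)(C)C)=C/[C@H]1Cl
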